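**Retrosynthetic overview**

1. Ring labels: C is the central 5-hydroxy-1,2,3-tris(aryloxy)benzene. E is the 4-chloro-3,5-dihydroxyphenyl group on O2 of C. B and D are the identical arm rings on O1 and O3 of C, numbered so that C1 bears O–A (or O–F) and C4 bears O–C. A and F are the terminal 2,4,6-trihydroxyphenoxy rings. B' and D' are the 2,4,6-trihydroxyphenyl rings bonded through carbon to C6 of B and D.
2. Feature: in B' and D' the carbon bonded to C6 of B or D sits between two C–O carbons, with a third C–O carbon para to it. This 2-arylphloroglucinol pattern equals the two carbons of an aryl ynol ether plus the four ring carbons of 3-ethoxycyclobutenone. The mirror plane through C2 and C5 of ring C makes the two sites equivalent.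
3. First disconnection: B' and D' are taken apart together (twofold Danheiser benzannulation) to a bis(aryl siloxyalkyne), so the tetra-ortho-oxygenated aryl–aryl bonds are never made by coupling. The alkynes come from two formyl groups.
4. Second disconnection: B–O–C and D–O–C come from a twofold Ullmann coupling of a ring C–E dibromide with an A–B arm phenol. E–O–C comes from a Chan–Lam arylation. A–O–B comes from SNAr on a fluoroarene activated by the same formyl group.
5. Ring order: A to F are bought as benzenes and joined E–O–C, A–O–B, then B–O–C together with D–O–C. B' and D' are built last and together from acyclic carbons. Desilylation and global ether cleavage finish the route.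

Key step: step 15

Remark: in compound 27 each new ring carries OH and OSi on its two ortho carbons, so both biaryl axes are stereogenic. 27 should therefore form as a mixture of atropisomers, which is carried on unseparated. Both axes lose their stereogenicity in step 16, and the target has no stereogenic element.

**Step 1**
Reactants: 1 2-chloro-1,3-dimethoxybenzene
Product: 2 2-(4-chloro-3,5-dimethoxyphenyl)-4,4,5,5-tetramethyl-1,3,2-dioxaborolane
Conditions: [Ir(OMe)(cod)]2 (1.5 mol %), 4,4'-di-tert-butyl-2,2'-bipyridine (3 mol %), B2pin2 (1.0 equiv), THF, 80 °C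
Reagents that add atoms: bis(pinacolato)diboron CC1(C)OB(OC1(C)C)B1OC(C)(C)C(C)(C)O1
Why: Iridium-catalysed aromatic C–H borylation is ruled by sterics, C5 is the only C–H of 1 without an ortho substituent, and the C–Cl bond is not touched.

**Step 2**
Reactants: 2 2-(4-chloro-3,5-dimethoxyphenyl)-4,4,5,5-tetramethyl-1,3,2-dioxaborolane
Product: 3 (4-chloro-3,5-dimethoxyphenyl)boronic acid
Conditions: NaIO4 (3 equiv), NH4OAc (3 equiv), acetone/H2O, rt
Reagents that add atoms: water O
Why: In this oxidative boronic ester hydrolysis, periodate destroys the diol as it is released, which pulls the equilibrium to the free boronic acid, the better partner for the copper-mediated step.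

**Step 3**
Reactants: 3 (4-chloro-3,5-dimethoxyphenyl)boronic acid; 4 2,6-dibromo-4-methoxyphenol
Product: 5 1,3-dibromo-2-(4-chloro-3,5-dimethoxyphenoxy)-5-methoxybenzene
Conditions: Cu(OAc)2 (1 equiv), pyridine (5 equiv), 4 Å MS, CH2Cl2, dry air (terminal oxidant), rt; 3 in excess (2 equiv)
Reagents that add atoms: none
Why: The Chan–Lam O-arylation with divalent copper runs at room temperature, accepts phenols with two ortho halogens when the boronic acid has no ortho substituent (as in 3), and leaves C–Br and C–Cl bonds intact.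

**Step 4**
Reactants: 6 3,4,5-trimethoxyaniline
Product: 7 3,4,5-trimethoxybenzenediazonium tetrafluoroborate
Conditions: NaNO2, 48 % aq HBF4, H2O, 0 °C; filter, wash (cold Et2O), dry
Reagents that add atoms: sodium nitrite [Na+].[O-]N=O; tetrafluoroboric acid [H+].F[B-](F)(F)F
Why: This is an ordinary diazotization in excess acid, and the sparingly soluble tetrafluoroborate salt precipitates and can be dried (first half of the Balz–Schiemann reaction).

**Step 5**
Reactants: 7 3,4,5-trimethoxybenzenediazonium tetrafluoroborate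
Product: 8 5-fluoro-1,2,3-trimethoxybenzene
Conditions: 1,2-dichlorobenzene, 120–140 °C, until N2 evolution ends
Reagents that add atoms: none
Why: In the Balz–Schiemann fluorodediazoniation, thermal loss of N2 leaves an aryl cation that takes fluoride from its own BF4 counter-ion.

**Step 6**
Reactants: 8 5-fluoro-1,2,3-trimethoxybenzene
Product: 9 4-fluoro-2,6-dimethoxyphenol
Conditions: BCl3 (1.2 equiv), CH2Cl2, −10 °C to rt; then H2O
Reagents that add atoms: none
Why: Lewis-acid ether cleavage with BCl3 selects the central methoxy group of a 1,2,3-trimethoxyarene, because that group is twisted out of conjugation, has the most basic oxygen, and places boron within reach of a neighbouring methoxy oxygen.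

**Step 7**
Reactants: 9 4-fluoro-2,6-dimethoxyphenol
Product: 10 5-fluoro-1,3-dimethoxy-2-(methoxymethoxy)benzene
Conditions: MeOCH2Cl, i-Pr2NEt, CH2Cl2, 0 °C to rt
Reagents that add atoms: chloromethyl methyl ether COCCl
Why: O-alkylation of the phenol gives an acetal that withstands butyllithium and hot carbonate and can later be removed with mild acid without affecting the methyl ethers.

**Step 8**
Reactants: 10 5-fluoro-1,3-dimethoxy-2-(methoxymethoxy)benzene
Product: 12 6-fluoro-2,4-dimethoxy-3-(methoxymethoxy)benzaldehyde, via aryllithium 11 (not isolated)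
Conditions: n-BuLi (1.1 equiv), THF, −78 °C, 1 h; DMF (3 equiv), −78 to 0 °C; H2O
Reagents that add atoms: N,N-dimethylformamide CN(C)C=O
Why: In this directed ortho-metalation the two ring C–H bonds of 10 are equivalent and each lies between F and OMe, so only one aryllithium can form, and at −78 °C DMF traps it before LiF can be lost.

**Step 9**
Reactants: 12 6-fluoro-2,4-dimethoxy-3-(methoxymethoxy)benzaldehyde; 13 2,4,6-trimethoxyphenol
Product: 14 2,4-dimethoxy-3-(methoxymethoxy)-6-(2,4,6-trimethoxyphenoxy)benzaldehyde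
Conditions: Cs2CO3 (2 equiv), DMSO, argon, 100 °C
Reagents that add atoms: none
Why: In this SNAr (addition–elimination) the ortho formyl group stabilizes the anionic adduct, fluoride is the best leaving group, and the poorly solvated caesium phenoxide in DMSO makes up for the three donor groups on the ring.

**Step 10**
Reactants: 14 2,4-dimethoxy-3-(methoxymethoxy)-6-(2,4,6-trimethoxyphenoxy)benzaldehyde
Product: 15 3-hydroxy-2,4-dimethoxy-6-(2,4,6-trimethoxyphenoxy)benzaldehyde
Conditions: 3 M aq HCl, THF, 45 °C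
Reagents that add atoms: none
Why: Acid hydrolysis cleaves the acetal-type methoxymethyl ether, while methyl ethers, the diaryl ether and the aldehyde (kept free by the aqueous medium) are stable.

**Step 11**
Reactants: 5 1,3-dibromo-2-(4-chloro-3,5-dimethoxyphenoxy)-5-methoxybenzene; 15 3-hydroxy-2,4-dimethoxy-6-(2,4,6-trimethoxyphenoxy)benzaldehyde (2 equivalents react, 2.4 used)
Product: 16 2-(4-chloro-3,5-dimethoxyphenoxy)-1,3-bis[3-formyl-2,6-dimethoxy-4-(2,4,6-trimethoxyphenoxy)phenoxy]-5-methoxybenzene
Conditions: CuI (20 mol %), picolinic acid (40 mol %), K3PO4 (5 equiv), DMSO, argon, 100–110 °C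
Reagents that add atoms: none
Why: This twofold Ullmann diaryl ether coupling uses monovalent copper with picolinic acid, a system made for ortho-substituted partners, C–Br reacts ahead of C–Cl, and the aldehydes have no α-hydrogen and tolerate K3PO4.

**Step 12**
Reactants: 16 the dialdehyde of step 11
Product: 17 bis(alkyne), as 16 with each formyl group replaced by ethynyl
Conditions: dimethyl (1-diazo-2-oxopropyl)phosphonate (3 equiv), K2CO3 (5 equiv), MeOH/THF 1:1, 0 °C to rt
Reagents that add atoms: dimethyl (1-diazo-2-oxopropyl)phosphonate CC(=O)C(=[N+]=[N-])P(=O)(OC)OC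
Why: The Ohira–Bestmann (Seyferth–Gilbert) homologation turns each non-enolizable aryl aldehyde into the terminal alkyne under carbonate in methanol, which affects no ether and no halide.

**Step 13**
Reactants: 17 bis(alkyne)
Product: 20 bis(siloxyalkyne), as 16 with each formyl group replaced by (triisopropylsilyloxy)ethynyl, via bis(lithium acetylide) 18 (not isolated), via bis(lithium ynolate) 19 (not isolated)
Conditions: t-BuOOH (2.4 equiv, anhydrous in decane), LiN(SiMe3)2 (5 equiv), THF, −78 to 0 °C; then i-Pr3SiOTf (3 equiv), −78 to 0 °C; rapid filtration through Et3N-deactivated silica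
Reagents that add atoms: tert-butyl hydroperoxide CC(C)(C)OO; triisopropylsilyl trifluoromethanesulfonate CC(C)[Si](C(C)C)(C(C)C)OS(=O)(=O)C(F)(F)F
Why: Electrophilic oxygen transfer from LiOO-t-Bu to a lithium acetylide gives the ynolate, a known route to aryl ynolates, and the bulky silyl triflate silylates it on oxygen rather than carbon.

**Step 14**
Reactants: 21 ethoxyacetylene
Product: 22 3-ethoxycyclobut-2-en-1-one
Conditions: ketene gas (from pyrolysis of acetone in a ketene generator), CH2Cl2, 0 °C to rt; distillation under reduced pressure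
Reagents that add atoms: ketene C=C=O
Why: In this thermal (2+2) cycloaddition of ketene with an ynol ether, the nucleophilic terminal alkyne carbon bonds to the ketene carbonyl carbon, which places the ethoxy group at C3.

**Step 15**
Reactants: 20 bis(siloxyalkyne); 22 3-ethoxycyclobut-2-en-1-one (2 equivalents react, about 5 used)
Product: 27 protected octaaryl compound, as 16 with each formyl group replaced by 4-ethoxy-2-hydroxy-6-(triisopropylsilyloxy)phenyl, via (1-ethoxyvinyl)ketene 23 (not isolated), via bis(vinylcyclobutenone) 24 (not isolated), via bis(dienylketene) 25 (not isolated), via bis(cyclohexadienone) 26 (not isolated)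
Conditions: 22 added in portions, degassed toluene, sealed tube, 110 °C; then K2CO3, MeOH/THF, rt (cleaves any aryl ester formed from excess 23)
Reagents that add atoms: none
Why: On heating, 22 opens by a 4π electrocyclic reaction of its C1–C4 bond to ketene 23, whose C=C=O unit adds in a (2+2) sense to each siloxyalkyne of 20 to give the 2-aryl-3-siloxy-4-(1-ethoxyvinyl)cyclobutenones of 24, and these open again (4π) to the dienylketenes of 25. Rings B' and D' each close by 6π electrocyclization between the ketene carbon and the terminal CH2 of the former vinyl group (26), and tautomerization to the phenol makes the cascade irreversible through aromatization. In net terms the two alkyne carbons end up between C1 and C2 of 22 (new bonds C1–C(aryl) and C2–C(OSi), four new C–C bonds in all), and the crowded aryl–aryl bond at C6 of B and D is simply the former aryl–alkyne bond. The closest known reaction type is the Danheiser benzannulation of cyclobutenones with trialkylsiloxyalkynes to resorcinol monosilyl ethers, whose usual scope is stretched here by the 3-alkoxy group, the di-ortho-substituted aryl group and the twofold use. The selectivity needed is the orientation of the ketene–alkyne addition, and the siloxy oxygen secures it by making the aryl-bearing alkyne carbon the nucleophile that attacks the ketene carbonyl carbon, which puts the biaryl carbon between C–OH and C–OSi and the ethoxy group para to it. No lasting stereocentre is formed (C4 of 24 is lost on ring opening, the axes of 27 are dealt with in step 16), and the medium, free of metal and base, leaves methyl ethers, diaryl ethers and the C–Cl bond alone while the two remote alkynes react independently.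

**Step 16**
Reactants: 27 protected octaaryl compound
Product: 28 tetraphenol, as 16 with each formyl group replaced by 4-ethoxy-2,6-dihydroxyphenyl
Conditions: Bu4NF (2.5 equiv), AcOH (2.5 equiv), THF, 0 °C
Reagents that add atoms: none
Why: Fluoride cleaves the aryl silyl ethers through the strong Si–F bond, the acetic acid buffer keeps the electron-rich phenols protonated, and the atropisomers of 27 merge into one compound.

**Step 17**
Reactants: 28 tetraphenol
Product: 29 target CNP0275555.0
Conditions: BBr3 (about 40 equiv, 1 M in CH2Cl2), CH2Cl2, argon, −78 °C to rt; ice-water; EtOAc extraction; Sephadex LH-20 or C18 with degassed solvents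
Reagents that add atoms: none
Why: BBr3 cleaves alkyl aryl ethers by bromide attack on the sp3 carbon of the boron-bound ether, so the thirteen methyl and two ethyl groups leave, while diaryl ethers and the aryl chloride, which offer only sp2 carbons, should stay.

**Compound list**

1 | 2-chloro-1,3-dimethoxybenzene | COc1cccc(OC)c1Cl | starting material
2 | 2-(4-chloro-3,5-dimethoxyphenyl)-4,4,5,5-tetramethyl-1,3,2-dioxaborolane | COc1cc(B2OC(C)(C)C(C)(C)O2)cc(OC)c1Cl | intermediate
3 | (4-chloro-3,5-dimethoxyphenyl)boronic acid | COc1cc(B(O)O)cc(OC)c1Cl | intermediate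
4 | 2,6-dibromo-4-methoxyphenol | COc1cc(Br)c(O)c(Br)c1 | starting material
5 | 1,3-dibromo-2-(4-chloro-3,5-dimethoxyphenoxy)-5-methoxybenzene | COc1cc(Br)c(Oc2cc(OC)c(Cl)c(OC)c2)c(Br)c1 | intermediate
6 | 3,4,5-trimethoxyaniline | COc1cc(N)cc(OC)c1OC | starting material
7 | 3,4,5-trimethoxybenzenediazonium tetrafluoroborate | COc1cc([N+]#N)cc(OC)c1OC.F[B-](F)(F)F | intermediate
8 | 5-fluoro-1,2,3-trimethoxybenzene | COc1cc(F)cc(OC)c1OC | intermediate
9 | 4-fluoro-2,6-dimethoxyphenol | COc1cc(F)cc(OC)c1O | intermediate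
10 | 5-fluoro-1,3-dimethoxy-2-(methoxymethoxy)benzene | COCOc1c(OC)cc(F)cc1OC | intermediate
11 | [6-fluoro-2,4-dimethoxy-3-(methoxymethoxy)phenyl]lithium (not isolated) | [Li]c1c(F)cc(OC)c(OCOC)c1OC | intermediate
12 | 6-fluoro-2,4-dimethoxy-3-(methoxymethoxy)benzaldehyde | O=Cc1c(F)cc(OC)c(OCOC)c1OC | intermediate
13 | 2,4,6-trimethoxyphenol | COc1cc(OC)c(O)c(OC)c1 | starting material
14 | 2,4-dimethoxy-3-(methoxymethoxy)-6-(2,4,6-trimethoxyphenoxy)benzaldehyde | O=Cc1c(Oc2c(OC)cc(OC)cc2OC)cc(OC)c(OCOC)c1OC | intermediate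
15 | 3-hydroxy-2,4-dimethoxy-6-(2,4,6-trimethoxyphenoxy)benzaldehyde | O=Cc1c(Oc2c(OC)cc(OC)cc2OC)cc(OC)c(O)c1OC | intermediate
16 | 2-(4-chloro-3,5-dimethoxyphenoxy)-1,3-bis[3-formyl-2,6-dimethoxy-4-(2,4,6-trimethoxyphenoxy)phenoxy]-5-methoxybenzene | COc1cc(Oc2c(OC)cc(Oc3c(OC)cc(OC)cc3OC)c(C=O)c2OC)c(Oc2cc(OC)c(Cl)c(OC)c2)c(Oc2c(OC)cc(Oc3c(OC)cc(OC)cc3OC)c(C=O)c2OC)c1 | intermediate
17 | bis(alkyne): 16 with ethynyl in place of each formyl | COc1cc(Oc2c(OC)cc(Oc3c(OC)cc(OC)cc3OC)c(C#C)c2OC)c(Oc2cc(OC)c(Cl)c(OC)c2)c(Oc2c(OC)cc(Oc3c(OC)cc(OC)cc3OC)c(C#C)c2OC)c1 | intermediate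
18 | bis(lithium acetylide) of 17 (not isolated) | COc1cc(Oc2c(OC)cc(Oc3c(OC)cc(OC)cc3OC)c(C#C[Li])c2OC)c(Oc2cc(OC)c(Cl)c(OC)c2)c(Oc2c(OC)cc(Oc3c(OC)cc(OC)cc3OC)c(C#C[Li])c2OC)c1 | intermediate
19 | bis(lithium ynolate) (not isolated) | COc1cc(Oc2c(OC)cc(Oc3c(OC)cc(OC)cc3OC)c(C#CO[Li])c2OC)c(Oc2cc(OC)c(Cl)c(OC)c2)c(Oc2c(OC)cc(Oc3c(OC)cc(OC)cc3OC)c(C#CO[Li])c2OC)c1 | intermediate
20 | bis(siloxyalkyne): 16 with (triisopropylsilyloxy)ethynyl in place of each formyl | COc1cc(Oc2c(OC)cc(Oc3c(OC)cc(OC)cc3OC)c(C#CO[Si](C(C)C)(C(C)C)C(C)C)c2OC)c(Oc2cc(OC)c(Cl)c(OC)c2)c(Oc2c(OC)cc(Oc3c(OC)cc(OC)cc3OC)c(C#CO[Si](C(C)C)(C(C)C)C(C)C)c2OC)c1 | intermediate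
21 | ethoxyacetylene | CCOC#C | starting material
22 | 3-ethoxycyclobut-2-en-1-one | CCOC1=CC(=O)C1 | intermediate
23 | (1-ethoxyvinyl)ketene, 3-ethoxybuta-1,3-dien-1-one (not isolated) | C=C(OCC)C=C=O | intermediate
24 | bis(vinylcyclobutenone): 16 with 4-(1-ethoxyvinyl)-1-oxo-3-(triisopropylsilyloxy)cyclobut-2-en-2-yl in place of each formyl (both arms drawn at the same stage, C4 centres transient and unassigned, not isolated) | COc1cc(Oc2c(OC)cc(Oc3c(OC)cc(OC)cc3OC)c(C3=C(O[Si](C(C)C)(C(C)C)C(C)C)C(C(=C)OCC)C3=O)c2OC)c(Oc2cc(OC)c(Cl)c(OC)c2)c(Oc2c(OC)cc(Oc3c(OC)cc(OC)cc3OC)c(C3=C(O[Si](C(C)C)(C(C)C)C(C)C)C(C(=C)OCC)C3=O)c2OC)c1 | intermediate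
25 | bis(dienylketene): each arm carries C(=C=O)–C(OSi-i-Pr3)=CH–C(OEt)=CH2 with ketene and vinyl termini cis on the central C=C (both arms drawn at the same stage, not isolated) | COc1cc(Oc2c(OC)cc(Oc3c(OC)cc(OC)cc3OC)c(C(=C=O)/C(O[Si](C(C)C)(C(C)C)C(C)C)=C\C(=C)OCC)c2OC)c(Oc2cc(OC)c(Cl)c(OC)c2)c(Oc2c(OC)cc(Oc3c(OC)cc(OC)cc3OC)c(C(=C=O)/C(O[Si](C(C)C)(C(C)C)C(C)C)=C\C(=C)OCC)c2OC)c1 | intermediate
26 | bis(cyclohexadienone): each arm carries 4-ethoxy-6-oxo-2-(triisopropylsilyloxy)cyclohexa-1,3-dien-1-yl (both arms drawn at the same stage, not isolated) | COc1cc(Oc2c(OC)cc(Oc3c(OC)cc(OC)cc3OC)c(C3=C(O[Si](C(C)C)(C(C)C)C(C)C)C=C(OCC)CC3=O)c2OC)c(Oc2cc(OC)c(Cl)c(OC)c2)c(Oc2c(OC)cc(Oc3c(OC)cc(OC)cc3OC)c(C3=C(O[Si](C(C)C)(C(C)C)C(C)C)C=C(OCC)CC3=O)c2OC)c1 | intermediate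
27 | protected octaaryl compound: 16 with 4-ethoxy-2-hydroxy-6-(triisopropylsilyloxy)phenyl in place of each formyl (mixture of atropisomers) | COc1cc(Oc2c(OC)cc(Oc3c(OC)cc(OC)cc3OC)c(-c3c(O)cc(OCC)cc3O[Si](C(C)C)(C(C)C)C(C)C)c2OC)c(Oc2cc(OC)c(Cl)c(OC)c2)c(Oc2c(OC)cc(Oc3c(OC)cc(OC)cc3OC)c(-c3c(O)cc(OCC)cc3O[Si](C(C)C)(C(C)C)C(C)C)c2OC)c1 | intermediate
28 | tetraphenol: 16 with 4-ethoxy-2,6-dihydroxyphenyl in place of each formyl | COc1cc(Oc2c(OC)cc(Oc3c(OC)cc(OC)cc3OC)c(-c3c(O)cc(OCC)cc3O)c2OC)c(Oc2cc(OC)c(Cl)c(OC)c2)c(Oc2c(OC)cc(Oc3c(OC)cc(OC)cc3OC)c(-c3c(O)cc(OCC)cc3O)c2OC)c1 | intermediate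
29 | CNP0275555.0 | Oc1cc(O)c(Oc2cc(O)c(Oc3cc(O)cc(Oc4c(O)cc(Oc5c(O)cc(O)cc5O)c(-c5c(O)cc(O)cc5O)c4O)c3Oc3cc(O)c(Cl)c(O)c3)c(O)c2-c2c(O)cc(O)cc2O)c(O)c1 | target

**Step count**

Total step count: 17.
Longest linear sequence: 13 steps (steps 4 to 13, then 15 to 17, starting from 6).

**Three steps most likely to fail**

**Step 15.**
- What may go wrong: the vinylogous-ester stabilization of 22 may slow its electrocyclic opening so much that ketene dimerization and thermal decay of the siloxyalkynes outrun the (2+2) addition. Shielding by the two ortho substituents may also stop the reaction after one arm.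
- Fallback: it sets out from 20 and comes back at 24, which goes on to 27. Ketene 23 is generated without heat by the diazoketone variant of the same benzannulation.
- Ethyl vinyl ether is lithiated (t-BuLi, THF, −78 to 0 °C) to 1-ethoxyvinyllithium F1.
- F1 is acylated with N-methoxy-N-methylacetamide to 3-ethoxybut-3-en-2-one F2.
- Detrifluoroacetylative diazo transfer follows. LiN(SiMe3)2 and CF3CO2CH2CF3 in THF at −78 °C give 5-ethoxy-1,1,1-trifluorohex-5-ene-2,4-dione F3. MsN3, Et3N and H2O in MeCN then give 1-diazo-3-ethoxybut-3-en-2-one F4.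
- F4 is irradiated together with 20 in CH2Cl2 at rt, at 365 nm or longer, where the polyaryl ether does not absorb. This triggers a photochemical Wolff rearrangement to 23, which should add to 20 to give 24. Short heating in toluene then carries 24 through 25 and 26 to 27.

**Step 11.**
- What may go wrong: each C–Br bond lies next to an aryloxy group and the phenol has two ortho methoxy groups. Copper insertion and C–O bond formation may therefore be slow, with hydrodebromination and stalling after the first coupling.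
- Fallback: it sets out from 4 and 15, uses 3 at the end, and comes back at 16. The two arm ethers are made by addition–elimination on a quinone, and the E–O–C bond is made last.
- Phenol 4 is oxidized (PhI(OAc)2, MeCN/H2O, 0 °C) to 2,6-dibromo-1,4-benzoquinone F5.
- The two vinylogous acyl bromide positions of F5 are substituted by the phenoxide of 15 (2 equiv, Cs2CO3, MeCN, 0 °C to rt) to give the 2,6-bis(aryloxy)-1,4-benzoquinone F6.
- Na2S2O4 (THF/H2O, rt) reduces F6 to the 2,6-bis(aryloxy)hydroquinone F7.
- The unhindered 4-hydroxyl of F7 is methylated (MeI, 1 equiv, K2CO3, acetone) to the 4-methoxy-2,6-bis(aryloxy)phenol F8.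
- The remaining hydroxyl of F8 is arylated with 3 under the conditions of step 3 to give 16.

**Step 17.**
- What may go wrong: some of the fifteen alkyl ethers may resist cleavage. Long exposure to acid may bring cyclodehydration across the biaryl bonds or scission of the most electron-rich diaryl ethers. The free polyphenol may oxidize in air or be lost on chromatography.
- Fallback: it sets out from 28 and comes back at 29. The crude product of the BBr3 treatment is not purified.
- It is acetylated at once (Ac2O, pyridine, catalytic 4-dimethylaminopyridine, rt) to the nonadecaacetate F9.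
- F9 is stable to air and silica, so it can be separated from partly alkylated material, which can be resubmitted to BBr3.
- Acid methanolysis (catalytic AcCl in degassed MeOH, rt) then releases 29, and only evaporation is needed afterwards.

**Further compounds**

F1 | step 15 | 1-ethoxyvinyllithium | [Li]C(=C)OCC
F2 | step 15 | 3-ethoxybut-3-en-2-one | C=C(OCC)C(C)=O
F3 | step 15 | 5-ethoxy-1,1,1-trifluorohex-5-ene-2,4-dione | C=C(OCC)C(=O)CC(=O)C(F)(F)F
F4 | step 15 | 1-diazo-3-ethoxybut-3-en-2-one | C=C(OCC)C(=O)C=[N+]=[N-]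
F5 | step 11 | 2,6-dibromo-1,4-benzoquinone | O=C1C=C(Br)C(=O)C(Br)=C1
F6 | step 11 | 2,6-bis[3-formyl-2,6-dimethoxy-4-(2,4,6-trimethoxyphenoxy)phenoxy]-1,4-benzoquinone | O=C1C=C(Oc2c(OC)cc(Oc3c(OC)cc(OC)cc3OC)c(C=O)c2OC)C(=O)C(Oc2c(OC)cc(Oc3c(OC)cc(OC)cc3OC)c(C=O)c2OC)=C1
F7 | step 11 | 2,6-bis[3-formyl-2,6-dimethoxy-4-(2,4,6-trimethoxyphenoxy)phenoxy]benzene-1,4-diol | Oc1cc(Oc2c(OC)cc(Oc3c(OC)cc(OC)cc3OC)c(C=O)c2OC)c(O)c(Oc2c(OC)cc(Oc3c(OC)cc(OC)cc3OC)c(C=O)c2OC)c1
F8 | step 11 | 2,6-bis[3-formyl-2,6-dimethoxy-4-(2,4,6-trimethoxyphenoxy)phenoxy]-4-methoxyphenol | COc1cc(Oc2c(OC)cc(Oc3c(OC)cc(OC)cc3OC)c(C=O)c2OC)c(O)c(Oc2c(OC)cc(Oc3c(OC)cc(OC)cc3OC)c(C=O)c2OC)c1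
F9 | step 17 | nonadecaacetate of 29 | CC(=O)Oc1cc(OC(C)=O)c(Oc2cc(OC(C)=O)c(Oc3cc(OC(C)=O)cc(Oc4c(OC(C)=O)cc(Oc5c(OC(C)=O)cc(OC(C)=O)cc5OC(C)=O)c(-c5c(OC(C)=O)cc(OC(C)=O)cc5OC(C)=O)c4OC(C)=O)c3Oc3cc(OC(C)=O)c(Cl)c(OC(C)=O)c3)c(OC(C)=O)c2-c2c(OC(C)=O)cc(OC(C)=O)cc2OC(C)=O)c(OC(C)=O)c1
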